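**Retrosynthetic overview**

1. Target 11 (chain numbered C1–C7 as heptan-3-one, ring B on C1, ring A on C7) comes from adduct 9 by reduction of a C6–S bond and cleavage of two benzyl ethers.
2. Adduct 9 is cut between C4 and C5 into two natural phenylpropanoid monomers: zingerone (ring B, C1–C4, used as its C4 xanthate 6) and eugenol (ring A, C7–C5, used as benzyl ether 8).
3. Enabling feature: the C3 ketone lets C4 (the former methyl carbon of zingerone) carry a carbon radical, stored as an S-xanthate. C5=C6 is the terminal double bond of eugenol's allyl group and takes that radical at its CH2 end, C5. Both carbons are natively nucleophilic (enol carbon, alkene terminus), so this is a union of like polarity made by radical group transfer.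
4. No ring is formed at any stage: both 4-hydroxy-3-methoxyphenyl rings are bought in. Benzyl ethers mask the phenolic O–H groups, which would otherwise quench the radical chain.

Key step: step 5

Remark: the target is achiral. The only stereocenter on the route (C6 of 9) forms as a racemate and is deleted in step 6. LDA is taken as a commercial solution.

**Step 1**
Reactants: 1 zingerone
Product: 2 4-[4-(benzyloxy)-3-methoxyphenyl]butan-2-one (O-benzylzingerone)
Conditions: BnBr, K2CO3, acetone, reflux
Reagents that add atoms: benzyl bromide, BrCc1ccccc1
Why: Williamson ether synthesis; carbonate forms the phenoxide, which is benzylated chemoselectively, while the ketone is not enolized to a useful extent by this weak base.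

**Step 2**
Reactants: 2 O-benzylzingerone
Product: 5 4-[4-(benzyloxy)-3-methoxyphenyl]-1-bromobutan-2-one, via lithium enolate 3 (not isolated), via silyl enol ether 4 (not isolated)
Conditions: LDA, THF, −78 °C (slow addition of 2); TMSCl, −78 → 0 °C; volatiles removed, pentane filtration; NBS, THF, 0 °C
Reagents that add atoms: N-bromosuccinimide, O=C1CCC(=O)N1Br (Br in 5); chlorotrimethylsilane, C[Si](C)(C)Cl (Me3Si only in intermediate 4); lithium diisopropylamide, [Li+].CC(C)[N-]C(C)C (Li only in intermediate 3)
Why: Kinetic enolate formation with LDA at −78 °C removes a proton from the less hindered CH3 group, O-silylation fixes this regiochemistry, and α-bromination of the silyl enol ether with NBS should place bromine only on the former methyl carbon, faster than NBS attacks the dialkoxyarene.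

**Step 3**
Reactants: 5 bromoketone
Product: 6 S-{4-[4-(benzyloxy)-3-methoxyphenyl]-2-oxobutyl} O-ethyl carbonodithioate
Conditions: EtOC(S)SK, acetone, 0 °C → rt
Reagents that add atoms: potassium O-ethyl xanthate, CCOC(=S)[S-].[K+]
Why: SN2 displacement of the activated primary α-keto bromide by the soft sulfur nucleophile, the standard preparation of S-(2-oxoalkyl) xanthates.

**Step 4**
Reactants: 7 eugenol
Product: 8 4-allyl-1-(benzyloxy)-2-methoxybenzene (O-benzyleugenol)
Conditions: BnBr, K2CO3, acetone, reflux
Reagents that add atoms: benzyl bromide, BrCc1ccccc1
Why: Williamson ether synthesis; carbonate is too weak to isomerize the allyl group to the conjugated propenyl isomer.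

**Step 5**
Reactants: 6 xanthate; 8 O-benzyleugenol (1.5 equiv)
Product: 9 S-{1,7-bis[4-(benzyloxy)-3-methoxyphenyl]-5-oxoheptan-2-yl} O-ethyl carbonodithioate (racemic)
Conditions: dilauroyl peroxide (5 mol% portions until 6 is consumed), degassed EtOAc (about 1 M), reflux, Ar
Reagents that add atoms: none
Why: Undecyl radicals from the peroxide release the 2-oxoalkyl radical (C4) from xanthate 6; this electrophilic radical adds to the unsubstituted terminus (C5) of the allyl group of 8, and the resulting unstabilized secondary C6 radical takes the xanthate group from a further molecule of 6, which carries the chain. The closest known reaction type is the Kharasch-type group-transfer radical addition of S-(2-oxoalkyl) xanthates to unactivated terminal alkenes by degenerative xanthate transfer. No ring is closed. The only new stereocenter, C6 bearing the xanthate, forms without control as a racemate, which does not matter because step 6 turns it into a CH2 group. The step needs regioselectivity for the C4–C5 bond, secured because the C–S bond of 6 fixes the radical site at C4 (not at the other α-carbon, C2) and because a monosubstituted alkene is attacked at its CH2 end. It also needs chain fidelity, secured by the benzyl ethers (no phenolic O–H), by the reversible storage of radicals as xanthates, which gives the C4 radical time to add to an unactivated alkene rather than to attack its own arene, and by the lower stability of the adduct radical, so that 9 should not re-enter the chain and oligomers should not form.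

**Step 6**
Reactants: 9 xanthate adduct
Product: 10 1,7-bis[4-(benzyloxy)-3-methoxyphenyl]heptan-3-one
Conditions: (Me3Si)3SiH, AIBN (cat., portions), toluene, 85 °C
Reagents that add atoms: none
Why: Radical-chain reductive C–S cleavage of Barton–McCombie type: the silyl radical adds to the thiocarbonyl sulfur, β-scission releases the secondary C6 radical, and this takes hydrogen from Si–H, while the ketone and benzyl ethers should stay untouched.

**Step 7**
Reactants: 10 dibenzyl ether
Product: 11 1,7-bis(4-hydroxy-3-methoxyphenyl)heptan-3-one
Conditions: H2 (1 atm), 10% Pd/C, EtOAc–EtOH, rt (10 purified by chromatography beforehand)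
Reagents that add atoms: none
Why: Catalytic hydrogenolysis of both aryl benzyl ethers; a dialkyl ketone and aryl methyl ethers are not reduced under these mild conditions.

**Compound list**

1 | zingerone, 4-(4-hydroxy-3-methoxyphenyl)butan-2-one | COc1cc(CCC(C)=O)ccc1O | starting material
2 | 4-[4-(benzyloxy)-3-methoxyphenyl]butan-2-one | COc1cc(CCC(C)=O)ccc1OCc1ccccc1 | intermediate
3 | lithium 4-[4-(benzyloxy)-3-methoxyphenyl]but-1-en-2-olate | [Li+].[O-]C(=C)CCc1ccc(OCc2ccccc2)c(OC)c1 | intermediate
4 | ({4-[4-(benzyloxy)-3-methoxyphenyl]but-1-en-2-yl}oxy)trimethylsilane | C=C(CCc1ccc(OCc2ccccc2)c(OC)c1)O[Si](C)(C)C | intermediate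
5 | 4-[4-(benzyloxy)-3-methoxyphenyl]-1-bromobutan-2-one | O=C(CBr)CCc1ccc(OCc2ccccc2)c(OC)c1 | intermediate
6 | S-{4-[4-(benzyloxy)-3-methoxyphenyl]-2-oxobutyl} O-ethyl carbonodithioate | CCOC(=S)SCC(=O)CCc1ccc(OCc2ccccc2)c(OC)c1 | intermediate
7 | eugenol, 4-allyl-2-methoxyphenol | C=CCc1ccc(O)c(OC)c1 | starting material
8 | 4-allyl-1-(benzyloxy)-2-methoxybenzene | C=CCc1ccc(OCc2ccccc2)c(OC)c1 | intermediate
9 | S-{1,7-bis[4-(benzyloxy)-3-methoxyphenyl]-5-oxoheptan-2-yl} O-ethyl carbonodithioate (racemic) | CCOC(=S)SC(Cc1ccc(OCc2ccccc2)c(OC)c1)CCC(=O)CCc1ccc(OCc2ccccc2)c(OC)c1 | intermediate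
10 | 1,7-bis[4-(benzyloxy)-3-methoxyphenyl]heptan-3-one | COc1cc(CCCCC(=O)CCc2ccc(OCc3ccccc3)c(OC)c2)ccc1OCc1ccccc1 | intermediate
11 | 1,7-bis(4-hydroxy-3-methoxyphenyl)heptan-3-one | COc1cc(CCCCC(=O)CCc2ccc(O)c(OC)c2)ccc1O | target

**Step count and risks**

Total steps: 7. Longest linear sequence: 6 (steps 1, 2, 3, 5, 6, 7 from zingerone); the eugenol arm is step 4.

Step 5. What may go wrong: short radical chains. The C4 radical or initiator radicals may abstract the doubly activated benzylic and allylic hydrogen at C7 of 8, or a benzylic hydrogen of the ethers, and the stabilized radicals so formed end chains, so that conversion stalls. Fallback: a polar union of the same two carbons with reversed roles, setting out from 8 and 5. Hydroboration of 8 with 9-BBN-H (THF, rt) places boron on C5 and gives 9-{3-[4-(benzyloxy)-3-methoxyphenyl]propyl}-9-borabicyclo[3.3.1]nonane F1. Bromoketone 5 and potassium 2,6-di-tert-butylphenoxide are then added (THF, 0 °C). The α-bromo enolate binds boron through C4, the primary alkyl group shifts from boron to C4 with loss of bromide (1,2-metallate shift, the known base-mediated α-alkylation of α-bromo ketones with B-alkyl-9-BBN), and the phenol protonates the boron enolate. After aqueous work-up this should give 10, where the fallback comes back to the route; 6, 9 and step 6 are bypassed.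

Step 2. What may go wrong: loss of regiocontrol through proton exchange between the kinetic enolate and ketone not yet deprotonated, or through isomerization of the silyl enol ether, which would bring bromine to the internal α-carbon; in addition, double bromination or bromination of the electron-rich ring. Fallback: the regiochemistry is fixed structurally by cutting out the methyl carbon and putting it back as CH2Br, setting out from 2. Haloform reaction (NaOCl, aq. NaOH, dioxane, 0 °C → rt, then acid) should give 3-[4-(benzyloxy)-3-methoxyphenyl]propanoic acid F2. Oxalyl chloride with catalytic DMF in CH2Cl2 converts it into 3-[4-(benzyloxy)-3-methoxyphenyl]propanoyl chloride F3. Excess diazomethane in Et2O at 0 °C (the diazoketone stage of an Arndt–Eistert sequence) gives 4-[4-(benzyloxy)-3-methoxyphenyl]-1-diazobutan-2-one F4. 48% aqueous HBr in Et2O at 0 °C then gives 5, where the fallback comes back to the route.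

Step 7. What may go wrong: poisoning of the palladium surface by sulfur-containing residues carried over from steps 5 and 6, so that debenzylation stops part-way. Fallback: a non-reductive, homogeneous debenzylation, setting out from 10. BCl3 with pentamethylbenzene as cation scavenger (CH2Cl2, −78 °C) transfers both benzyl groups to the scavenger; the aryl methyl ethers and the ketone should survive at this temperature. The fallback comes back at 11 and makes no new intermediate.

**Further compounds**

F1 | step 5 | 9-{3-[4-(benzyloxy)-3-methoxyphenyl]propyl}-9-borabicyclo[3.3.1]nonane | COc1cc(CCCB2C3CCCC2CCC3)ccc1OCc1ccccc1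
F2 | step 2 | 3-[4-(benzyloxy)-3-methoxyphenyl]propanoic acid | COc1cc(CCC(=O)O)ccc1OCc1ccccc1
F3 | step 2 | 3-[4-(benzyloxy)-3-methoxyphenyl]propanoyl chloride | COc1cc(CCC(=O)Cl)ccc1OCc1ccccc1
F4 | step 2 | 4-[4-(benzyloxy)-3-methoxyphenyl]-1-diazobutan-2-one | COc1cc(CCC(=O)C=[N+]=[N-])ccc1OCc1ccccc1
F0 | step 7 | none | none
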